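1. Starting material is conserved: what leaves its reading stands as product or is held on catalyst. The flasks, the earlier runs and the questions are these.

| flask | starting material | partner | free catalyst | temperature | remark | time |
|---|---|---|---|---|---|---|
| cedar | 10 mM | 25 mM | 2.5 mM | 22 °C | run made earlier |  |
| maple | 10 mM | 25 mM | 11 mM | 50 °C | run made earlier |  |
| elm | 10 mM | 19 mM | 2 mM | 22 °C | run made earlier |  |
| eta | 10 mM | 25.0 mM | 2.0 mM | 40 °C |  | 10 h |
| zeta | 10 mM | 12.0 mM | 2.0 mM | 60 °C |  | 10 h |
| alpha | 3.0 mM | 15.0 mM | 2.0 mM | 40 °C |  | 10 h |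
| epsilon | 10 mM | 25.0 mM | 2.0 mM | 60 °C |  | 10 h |
| gamma | 5.0 mM | 25.0 mM | 8.0 mM | 10 °C |  | 10 h |

| run | time / h | product / % | starting material / % |
|---|---|---|---|
| cedar | 1.33 | 0 | 96 |
| cedar | 3.00 | 3 | 90 |
| cedar | 6.00 | 2 | 84 |
| cedar | 10.0 | 0 | 80 |
| cedar | 12.0 | 4 | 78 |
| cedar | 20.0 | 7 | 76 |
| maple | 0.833 | 9 | 42 |
| maple | 1.50 | 26 | 26 |
| maple | 2.50 | 45 | 12 |
| maple | 3.00 | 53 | 11 |
| maple | 4.00 | 71 | 7 |
| maple | 5.00 | 76 | 2 |
| elm | 1.33 | 0 | 96 |
| elm | 2.50 | 0 | 94 |
| elm | 5.00 | 3 | 88 |
| elm | 10.0 | 0 | 84 |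
| elm | 20.0 | 4 | 79 |

(scatter of a reading: 2 percentage points)



- ranking by amount of product, in percent of the starting material charged, from high to low, at 10 h (eta / zeta / alpha / epsilon / gamma)
- the same order at 40 h (eta / zeta / alpha / epsilon / gamma)
- the amount of product, in percent of the starting material charged of the flask you put first, at 10 h
- the amount of product, in percent of the starting material charged of the flask you put last, at 10 h

2. I took one starting material lost per catalyst charged as the zero of the scale. By 20.0 h cedar had lost 0.960 per catalyst, and by 20.0 h elm had lost 1.05. Cedar's product then read 7% against 24.0% of starting material lost, so in cedar at 22 °C the catalyst had loaded and turned slowly.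

3. First rung, loading. In maple at 0.833 h, the balance left 4.90 mM held on catalyst. Maple's starting-material reading at that time gives a half-life of about 0.666 h.

4. Second rung, the round. I defined the round rate ν as product made per catalyst charged per hour, the turnover frequency averaged over the catalyst charged. Maple's readings from 0.833 h to 4.00 h give 0.178 h⁻¹, so a round took 5.62 h, longer than the loading half-life. Cedar gives 0.0140 h⁻¹, but from one reading with a scatter of 2 percentage points, so it is soft.

5. Third rung, the whole charge. Epsilon has the starting material and partner charges of cedar and maple. An Arrhenius line through the two rates gives an activation energy Ea of 72.0 kJ mol⁻¹. The round rate of epsilon at 60 °C is then reckoned as ν′ = 0.398 h⁻¹. Epsilon needs n = 5.00 rounds, which I reckoned at 12.6 h, longer than 10 h. For 10 h that gives 3.98 rounds, so I reckoned 79.6% product.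

6. The forecast gave epsilon > zeta > alpha > eta > gamma at 10 h and epsilon > zeta > alpha > eta > gamma at 40 h, with 92% on top and 0.4% last. Its ground was that “this complex turns over slowly”. Its top stood above my figure.

7. The flasks gave epsilon > zeta > alpha > eta > gamma at 10 h and epsilon > zeta > alpha > eta > gamma at 40 h, with 83.3% on top and 0.0333% last.

    starting material + free catalyst ⇌ catalyst intermediate A (K = 2300 M⁻¹, k = 68.0 M⁻¹ h⁻¹, Ea = 57.0 kJ mol⁻¹, ΔH = −31.0 kJ mol⁻¹)
    partner + catalyst intermediate A ⇌ catalyst intermediate B (K = 120 M⁻¹, k = 23.0 M⁻¹ h⁻¹, Ea = 67.0 kJ mol⁻¹, ΔH = −83.0 kJ mol⁻¹)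
    catalyst intermediate B ⇌ by-product + catalyst intermediate C (K = 0.0110 M, k = 1.90 h⁻¹, Ea = 91.0 kJ mol⁻¹, ΔH = 48.0 kJ mol⁻¹)
    catalyst intermediate C → free catalyst + product (k = 0.680 h⁻¹, Ea = 99.0 kJ mol⁻¹)
    partner + by-product ⇌ idle adduct, settled at all times (K = 15.0 M⁻¹, ΔH = −69.0 kJ mol⁻¹)
    catalyst intermediate C → spent catalyst (k = 0.0140 h⁻¹, Ea = 112 kJ mol⁻¹)
    (constants at 40 °C)

Epsilon's 83.3% is 4.17 of its 5.00 rounds, against the 3.98 from ν′. Carried down to 35 °C, ν′ becomes 0.0483 h⁻¹, or 0.483 rounds, and that repeat of epsilon made 14.0%, which is 0.700 rounds. In epsilon at 10.0 h, the binding of starting material to free catalyst relaxed, both ways together, with a half-life of 0.835 h, longer than the 0.10 h of catalyst intermediate C by its product-making step alone. Of the catalyst charged, epsilon then held 67.9% free, 16.1% as catalyst intermediate A, 1.76% as catalyst intermediate B, 2.61% as catalyst intermediate C and 11.6% as spent catalyst.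

(The data were computed with constants of no real substance, noise included.)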